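- A molecule of starting material leaves by one of a few exits, so I follow it to the fork: quench by the protic impurity on one side, target or homo dimer on the other.

| flask | starting material | protic impurity | remark | time |
|---|---|---|---|---|
| elm | 0.068 M | 0.023 M | run made earlier |  |
| ash | 0.068 M | 0.22 M | run made earlier |  |
| autumn | 0.068 M | 0.0200 M |  | 15 h |
| winter | 0.068 M | 0.0400 M |  | 15 h |
| noon | 0.068 M | 0.0800 M |  | 15 h |
| spring | 0.068 M | 0.150 M |  | 15 h |

| run | time / h | target / % | starting material / % |
|---|---|---|---|
| elm | 0.833 | 4.0 | 89.8 |
| elm | 2.00 | 13.9 | 80.9 |
| elm | 5.00 | 22.2 | 60.1 |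
| elm | 10.0 | 25.2 | 42.1 |
| ash | 1.33 | 7.6 | 79.9 |
| ash | 4.00 | 16.8 | 54.8 |
| ash | 6.00 | 17.3 | 44.1 |
| ash | 10.0 | 17.7 | 27.5 |

(readings scatter by 1 percentage point)
- a species is counted by the starting material in it: one homo dimer counts as two
- reactions considered so far: target <-> isomer of the product A; starting material + protic impurity -> quenched substrate; isomer of the product A <-> isomer of the product B; target -> over-reaction product; starting material <-> target; isomer of the product B <-> starting material; 2 starting material -> homo dimer
- "hardly changes" means that all values lie within two and a half points (for a concentration: within two and a half percent of the largest)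
- amount of target at the end, in percent of the starting material charged for autumn, winter, noon, spring, in this order
- how the row runs (rises all the way / hardly changes / falls all the way / falls, then rises / rises, then falls)

- The level comes from elm, whose target reads 25.2 % at 10.0 h. I carry that level unchanged to 15 h: target in ash reads 16.8 % at 4.00 h and 17.7 % at 10.0 h. A miss of 1 percentage point in the elm reading moves my numbers by about as much, and the row still falls.
- Onward loss of target and the homo dimer exit need no number of their own: the charge is 0.068 M in elm and in the asked flasks, so I take them as shared and already inside the elm level.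
- The quench rate is the number I need most: the target reading in ash, 17.7 %, stands 7.5 points below elm at the same time, and the impurity charge is the one setting in which the two runs differ.
- Starting material decays on average at 0.0865 h⁻¹ in elm and faster, at 0.129 h⁻¹, in ash. I read the gap as a pseudo-first-order quench, which gives 0.216 L mol⁻¹ h⁻¹ per unit of impurity and leaves 0.0815 h⁻¹ for the other exits.
- Spring then gives 28.5 % as its quench share, the chance that a leaving molecule of starting material goes to quenched substrate. Autumn gives 5.04 % and elm 5.75 %.
- Scaling the elm level by what escapes the quench, I commit to 25.4 % of target in autumn and 19.1 % in spring, falling steadily between them.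
- The forecast reads 23 %, 21 %, 19 %, 16.5 %, falls all the way, on the ground that “More impurity diverts starting material, so the yield falls steadily”.
- The flask gives 23.7 %, 22.9 %, 21.4 %, 19.0 %: falls all the way.

    target ⇌ isomer of the product A (K = 0.0990, k = 6.20 × 10⁻⁶ s⁻¹)
    starting material + protic impurity → quenched substrate (k = 7.20 × 10⁻⁵ L mol⁻¹ s⁻¹)
    isomer of the product A ⇌ isomer of the product B (K = 1.50, k = 2.20 × 10⁻⁶ s⁻¹)
    target → over-reaction product (k = 1.60 × 10⁻⁵ s⁻¹)
    starting material ⇌ target (K = 1.10, k = 2.20 × 10⁻⁵ s⁻¹)
    isomer of the product B ⇌ starting material (k = 3.70 × 10⁻⁷ s⁻¹)
    2 starting material → homo dimer (k = 7.40 × 10⁻⁵ L mol⁻¹ s⁻¹)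

- Spring ends at 19.0 % of target with 88 % of its impurity charge still there. Its starting material has gone down to 23 %, so the quench share reckons 21.9 % as quenched substrate, and the flask holds 25.8 %. In autumn, with 34 % of starting material left, the same reckoning gives 3.33 %, and the flask holds 4.01 %.

The earlier runs and the new flask stem from a simulated flask with made-up constants; the scatter is artificial.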